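## Retrosynthetic overview

1. Glaucolide A comes from peripheral epoxidation of the C4=C5 alkene and an exchange of silyl groups for esters on a germacra-4,7(11)-dien-12,6-olide.
2. Key step: the ten-membered carbocycle and the butenolide close together. An acyclic ynal, CO and nickel combine in a [2+2+1] reaction that forms the C6–C7, C11–C12 and C12–O bonds.
3. The ynal comes from a copper/box Mukaiyama aldol between a 1,2-diketone and an enyne silyl enol ether (C9–C10 bond, sets C10). An ynone transfer hydrogenation then sets C8.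
4. The diketone comes from biacetyl monoketal and a C5 allylic bromide made from prenyl acetate. The enol ether comes from a silylated propargyl alcohol.
5. Ring order: carbocycle and lactone together in step 12, epoxide last in step 15.

Assumption: locants C1–C15 follow germacrane numbering (C1 ketone, C4/C5 epoxide, C6 lactone carbinol, C8 methacrylate carbinol, C10 acetoxy carbon, C12 lactone C=O, C13 acetoxymethyl), and compounds 1, 4 and 7 are bought.

## Route

Step 1
Reactants: 1 prenyl acetate (3-methylbut-2-en-1-yl acetate)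
Product: 2 (2E)-4-hydroxy-3-methylbut-2-en-1-yl acetate
Conditions: SeO2 (0.3 equiv), t-BuOOH (3 equiv), CH2Cl2, 0 °C to rt
Reagents that add atoms: tert-butyl hydroperoxide, CC(C)(C)OO
Why: Riley allylic oxidation (ene reaction, then 2,3-sigmatropic shift) attacks only the (E)-methyl group of the trisubstituted alkene, which fixes the E geometry of the later C4=C5 bond; no stereocenter forms.

Step 2
Reactants: 2 (2E)-4-hydroxy-3-methylbut-2-en-1-yl acetate
Product: 3 (2E)-4-bromo-3-methylbut-2-en-1-yl acetate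
Conditions: CBr4, PPh3, CH2Cl2, 0 °C
Reagents that add atoms: carbon tetrabromide, BrC(Br)(Br)Br
Why: The Appel reaction turns the primary allylic alcohol into the bromide under neutral conditions, without allylic transposition and without touching the acetate.

Step 3
Reactants: 3 (2E)-4-bromo-3-methylbut-2-en-1-yl acetate; 4 3,3-dimethoxybutan-2-one
Product: 6 (2E)-3-methyl-6,7-dioxooct-2-en-1-yl acetate, via keto ketal 5 (not isolated)
Conditions: LDA (commercial solution, 1.05 equiv), 4, THF, −78 °C; 3, −78 to 0 °C; then 0.5 M HCl, THF, rt, 1 h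
Reagents that add atoms: water, O
Why: The ketone has one enolisable position, so kinetic enolate SN2 alkylation with the primary allylic bromide makes C2–C3 cleanly, and dilute acid then hydrolyses the α-keto ketal far faster than the acetate.

Step 4
Reactants: 7 tert-butyldimethyl(prop-2-yn-1-yloxy)silane
Product: 8 5-(tert-butyldimethylsilyloxy)pent-3-yn-2-one
Conditions: n-BuLi, THF, −78 °C; N-methoxy-N-methylacetamide, −78 to 0 °C; then H2O
Reagents that add atoms: N-methoxy-N-methylacetamide, CC(=O)N(C)OC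
Why: In this Weinreb ketone synthesis the lithium acetylide adds once, and the chelated tetrahedral adduct collapses to the ynone only on quench.

Step 5
Reactants: 8 5-(tert-butyldimethylsilyloxy)pent-3-yn-2-one
Product: 9 5-(tert-butyldimethylsilyloxy)-2-(trimethylsilyloxy)pent-1-en-3-yne
Conditions: TMSOTf, Et3N, CH2Cl2, 0 °C
Reagents that add atoms: trimethylsilyl triflate, C[Si](C)(C)OS(=O)(=O)C(F)(F)F
Why: Soft enolisation and O-silylation can occur only toward the methyl group, so a single silyl enol ether forms.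

Step 6
Reactants: 6 (2E)-3-methyl-6,7-dioxooct-2-en-1-yl acetate; 9 5-(tert-butyldimethylsilyloxy)-2-(trimethylsilyloxy)pent-1-en-3-yne
Product: 11 (2E,7R)-12-(tert-butyldimethylsilyloxy)-7-hydroxy-3,7-dimethyl-6,9-dioxododec-2-en-10-yn-1-yl acetate, via trimethylsilyl ether 10 (not isolated)
Conditions: Cu(OTf)2 (10 mol %), (R,R)-t-Bu-box (11 mol %), THF, −78 °C; then 1 M HCl, THF, 0 °C, 15 min
Reagents that add atoms: none
Why: In this catalytic enantioselective Mukaiyama aldol the diketone chelates square-planar divalent copper, the enol silane attacks the less hindered acetyl carbonyl (methyl versus alkyl discrimination as known for 2,3-pentanedione), and the (R,R) ligand, mirror image of the established (S,S)-ligand/(S)-carbinol pairing, sets C10 as R.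

Step 7
Reactants: 11 (2E,7R)-12-(tert-butyldimethylsilyloxy)-7-hydroxy-3,7-dimethyl-6,9-dioxododec-2-en-10-yn-1-yl acetate
Product: 12 (2E,7R,9S)-12-(tert-butyldimethylsilyloxy)-7,9-dihydroxy-3,7-dimethyl-6-oxododec-2-en-10-yn-1-yl acetate
Conditions: Ru(p-cymene)[(S,S)-TsDPEN] (1 mol %), i-PrOH, rt
Reagents that add atoms: none
Why: Noyori asymmetric transfer hydrogenation reduces ynones rapidly under base-free conditions while the hindered dialkyl C1 ketone stays, and with the alkyne playing the part of the aryl group the (S,S) catalyst sets C8 as S by reagent control.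

Step 8
Reactants: 12 (2E,7R,9S)-12-(tert-butyldimethylsilyloxy)-7,9-dihydroxy-3,7-dimethyl-6-oxododec-2-en-10-yn-1-yl acetate
Product: 13 (2E,7R,9S)-9,12-bis(tert-butyldimethylsilyloxy)-7-hydroxy-3,7-dimethyl-6-oxododec-2-en-10-yn-1-yl acetate
Conditions: TBSCl, imidazole, DMF, rt
Reagents that add atoms: tert-butyldimethylsilyl chloride, CC(C)(C)[Si](C)(C)Cl
Why: Standard silyl ether formation takes only the secondary propargylic alcohol because the tertiary α-ketol hydroxyl is inert to TBSCl/imidazole.

Step 9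
Reactants: 13 (2E,7R,9S)-9,12-bis(tert-butyldimethylsilyloxy)-7-hydroxy-3,7-dimethyl-6-oxododec-2-en-10-yn-1-yl acetate
Product: 14 (2E,7R,9S)-9,12-bis(tert-butyldimethylsilyloxy)-1,7-dihydroxy-3,7-dimethyldodec-2-en-10-yn-6-one
Conditions: K2CO3 (0.2 equiv), MeOH, 0 °C
Reagents that add atoms: none
Why: Base-catalysed transesterification removes the only ester in the molecule, so no selectivity question arises, and the silyl ethers survive.

Step 10
Reactants: 14 (2E,7R,9S)-9,12-bis(tert-butyldimethylsilyloxy)-1,7-dihydroxy-3,7-dimethyldodec-2-en-10-yn-6-one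
Product: 15 (2E,7R,9S)-9,12-bis(tert-butyldimethylsilyloxy)-7-hydroxy-3,7-dimethyl-6-oxododec-2-en-10-ynal
Conditions: MnO2 (20 equiv), CH2Cl2, rt
Reagents that add atoms: none
Why: MnO2 oxidises only the allylic primary alcohol, keeps the E geometry of the enal, and cannot touch the tertiary alcohol.

Step 11
Reactants: 15 (2E,7R,9S)-9,12-bis(tert-butyldimethylsilyloxy)-7-hydroxy-3,7-dimethyl-6-oxododec-2-en-10-ynal
Product: 16 (2E,7R,9S)-7-acetoxy-9,12-bis(tert-butyldimethylsilyloxy)-3,7-dimethyl-6-oxododec-2-en-10-ynal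
Conditions: Ac2O (5 equiv), DMAP (0.5 equiv), Et3N, CH2Cl2, 35 °C
Reagents that add atoms: acetic anhydride, CC(=O)OC(C)=O
Why: DMAP-catalysed acylation acetylates the only free hydroxyl (tertiary, C10) with retention because the C–O bond is not broken.

Step 12
Reactants: 16 (2E,7R,9S)-7-acetoxy-9,12-bis(tert-butyldimethylsilyloxy)-3,7-dimethyl-6-oxododec-2-en-10-ynal
Product: 18 (4E,6R,8S,10R)-10-acetoxy-8,13-bis(tert-butyldimethylsilyloxy)-1-oxogermacra-4,7(11)-dien-12,6-olide, via nickeladihydrofuran 17 (not isolated)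
Conditions: Ni(cod)2 (1.1 equiv), IPr (1,3-bis(2,6-diisopropylphenyl)imidazol-2-ylidene, 1.1 equiv), toluene, 2 mM, 16 added over 8 h at 25 °C, then 40 °C, 2 h; then CO (1 atm), 25 °C, 1 h
Reagents that add atoms: carbon monoxide, [C-]#[O+]
Why: Proposed new method: a macrocyclic hetero-Pauson–Khand reaction run stoichiometrically on zerovalent nickel, in which IPr–Ni binds the alkyne and the aldehyde and oxidative cyclisation gives 17, the bulky carbene keeping the small CH2OTBS carbon (C11) next to nickel so that C6 bonds to C7 (exocyclic mode, ten-membered ring), after which CO inserts into the Ni–C11 bond and acyl–oxygen reductive elimination closes the butenolide, so both rings form in one flask; the closest known reactions are the hetero-Pauson–Khand cyclisation of short-tether ynals, nickel/carbene reductive ynal macrocyclisations with ligand-controlled exocyclic selectivity, and the carbonylation of isolated nickeladihydrofurans to butenolides; silyl ethers are used because a propargylic ester would β-eliminate from the C11–Ni bond, the β,β-disubstituted enal cannot react in the 1,4 mode without building a quaternary centre in an eight-membered ring, and the tert-alkyl C1 ketone should not bind nickel without a Lewis acid; C6 is set by C8, because allylic 1,3-strain holds H8 in the alkene plane toward C13 and the closing ring avoids a syn-pentane contact only when C5 and C9 leave the C6–C7–C8 plane on opposite faces, which is the natural relative configuration (descriptor R here, S in the target after the priority change).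

Step 13
Reactants: 18 (4E,6R,8S,10R)-10-acetoxy-8,13-bis(tert-butyldimethylsilyloxy)-1-oxogermacra-4,7(11)-dien-12,6-olide
Product: 19 (4E,6R,8S,10R)-10-acetoxy-8,13-dihydroxy-1-oxogermacra-4,7(11)-dien-12,6-olide
Conditions: HF·pyridine, pyridine, THF, 0 °C to rt
Reagents that add atoms: none
Why: Buffered fluoride desilylation cleaves both silyl ethers without base, so the acidic C6–H, the tertiary acetate and the lactone are untouched, and translactonisation to O8 is impossible because C8 is trans to C12 across C7=C11.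

Step 14
Reactants: 19 (4E,6R,8S,10R)-10-acetoxy-8,13-dihydroxy-1-oxogermacra-4,7(11)-dien-12,6-olide
Product: 21 (4E,6R,8S,10R)-10,13-diacetoxy-8-methacryloyloxy-1-oxogermacra-4,7(11)-dien-12,6-olide, via 13-monoacetate 20 (not isolated)
Conditions: AcCl (1.05 equiv), 2,4,6-collidine, CH2Cl2, −78 °C; then methacrylic anhydride (3 equiv), DMAP (0.2 equiv), Et3N, 0 °C to rt
Reagents that add atoms: acetyl chloride, CC(=O)Cl; methacrylic anhydride, C=C(C)C(=O)OC(=O)C(C)=C
Why: Rate-differentiated acylation takes the primary C13 alcohol first at low temperature, and DMAP-catalysed acylation then esterifies the remaining secondary C8 alcohol with retention, drawing any C8–O/C1 hemiketal back to the open keto form.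

Step 15
Reactants: 21 (4E,6R,8S,10R)-10,13-diacetoxy-8-methacryloyloxy-1-oxogermacra-4,7(11)-dien-12,6-olide
Product: 22 glaucolide A, (4R,5R,6S,8S,10R)-10,13-diacetoxy-4,5-epoxy-8-methacryloyloxy-1-oxogermacr-7(11)-en-12,6-olide
Conditions: mCPBA (1.2 equiv), NaHCO3, CH2Cl2, 0 °C
Reagents that add atoms: 3-chloroperoxybenzoic acid, O=C(OO)c1cccc(Cl)c1
Why: Prilezhaev epoxidation picks the only electron-rich alkene, is stereospecific (E alkene to trans epoxide), and attacks the peripheral face, which is the face carrying O6 when allylic 1,3-strain makes H6 eclipse the C15-bearing alkene, giving the threo C5/C6 relationship and thus 4R,5R.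

## Compound list

1 | prenyl acetate | CC(C)=CCOC(C)=O | starting material
2 | (2E)-4-hydroxy-3-methylbut-2-en-1-yl acetate | CC(=O)OC/C=C(C)/CO | intermediate
3 | (2E)-4-bromo-3-methylbut-2-en-1-yl acetate | CC(=O)OC/C=C(C)/CBr | intermediate
4 | 3,3-dimethoxybutan-2-one | CC(=O)C(C)(OC)OC | starting material
5 | (2E)-7,7-dimethoxy-3-methyl-6-oxooct-2-en-1-yl acetate (keto ketal) | CC(=O)OC/C=C(C)/CCC(=O)C(C)(OC)OC | intermediate
6 | (2E)-3-methyl-6,7-dioxooct-2-en-1-yl acetate | CC(=O)OC/C=C(C)/CCC(=O)C(C)=O | intermediate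
7 | tert-butyldimethyl(prop-2-yn-1-yloxy)silane | C#CCO[Si](C)(C)C(C)(C)C | starting material
8 | 5-(tert-butyldimethylsilyloxy)pent-3-yn-2-one | CC(=O)C#CCO[Si](C)(C)C(C)(C)C | intermediate
9 | 5-(tert-butyldimethylsilyloxy)-2-(trimethylsilyloxy)pent-1-en-3-yne | C=C(O[Si](C)(C)C)C#CCO[Si](C)(C)C(C)(C)C | intermediate
10 | trimethylsilyl ether of 11 (C10 R) | CC(=O)OC/C=C(C)/CCC(=O)[C@](C)(O[Si](C)(C)C)CC(=O)C#CCO[Si](C)(C)C(C)(C)C | intermediate
11 | (2E,7R)-12-(tert-butyldimethylsilyloxy)-7-hydroxy-3,7-dimethyl-6,9-dioxododec-2-en-10-yn-1-yl acetate | CC(=O)OC/C=C(C)/CCC(=O)[C@](C)(O)CC(=O)C#CCO[Si](C)(C)C(C)(C)C | intermediate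
12 | (2E,7R,9S)-12-(tert-butyldimethylsilyloxy)-7,9-dihydroxy-3,7-dimethyl-6-oxododec-2-en-10-yn-1-yl acetate | CC(=O)OC/C=C(C)/CCC(=O)[C@](C)(O)C[C@H](O)C#CCO[Si](C)(C)C(C)(C)C | intermediate
13 | (2E,7R,9S)-9,12-bis(tert-butyldimethylsilyloxy)-7-hydroxy-3,7-dimethyl-6-oxododec-2-en-10-yn-1-yl acetate | CC(=O)OC/C=C(C)/CCC(=O)[C@](C)(O)C[C@H](O[Si](C)(C)C(C)(C)C)C#CCO[Si](C)(C)C(C)(C)C | intermediate
14 | (2E,7R,9S)-9,12-bis(tert-butyldimethylsilyloxy)-1,7-dihydroxy-3,7-dimethyldodec-2-en-10-yn-6-one | OC/C=C(C)/CCC(=O)[C@](C)(O)C[C@H](O[Si](C)(C)C(C)(C)C)C#CCO[Si](C)(C)C(C)(C)C | intermediate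
15 | (2E,7R,9S)-9,12-bis(tert-butyldimethylsilyloxy)-7-hydroxy-3,7-dimethyl-6-oxododec-2-en-10-ynal | O=C/C=C(C)/CCC(=O)[C@](C)(O)C[C@H](O[Si](C)(C)C(C)(C)C)C#CCO[Si](C)(C)C(C)(C)C | intermediate
16 | (2E,7R,9S)-7-acetoxy-9,12-bis(tert-butyldimethylsilyloxy)-3,7-dimethyl-6-oxododec-2-en-10-ynal | O=C/C=C(C)/CCC(=O)[C@](C)(OC(C)=O)C[C@H](O[Si](C)(C)C(C)(C)C)C#CCO[Si](C)(C)C(C)(C)C | intermediate
17 | IPr-ligated nickeladihydrofuran (Ni bound to O6 and C11, C6–C7 bond formed) | CC(C)c1cccc(C(C)C)c1N2C=CN(c3c(C(C)C)cccc3C(C)C)C2=[Ni]4O[C@@H]5/C=C(C)/CCC(=O)[C@](C)(OC(C)=O)C[C@H](O[Si](C)(C)C(C)(C)C)C5=C4CO[Si](C)(C)C(C)(C)C | intermediate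
18 | (4E,6R,8S,10R)-10-acetoxy-8,13-bis(tert-butyldimethylsilyloxy)-1-oxogermacra-4,7(11)-dien-12,6-olide | CC(C)(C)[Si](C)(C)O[C@H]1C[C@@](C)(OC(C)=O)C(=O)CC/C(C)=C/[C@H]2OC(=O)C(CO[Si](C)(C)C(C)(C)C)=C12 | intermediate
19 | (4E,6R,8S,10R)-10-acetoxy-8,13-dihydroxy-1-oxogermacra-4,7(11)-dien-12,6-olide | O[C@H]1C[C@@](C)(OC(C)=O)C(=O)CC/C(C)=C/[C@H]2OC(=O)C(CO)=C12 | intermediate
20 | (4E,6R,8S,10R)-10,13-diacetoxy-8-hydroxy-1-oxogermacra-4,7(11)-dien-12,6-olide | O[C@H]1C[C@@](C)(OC(C)=O)C(=O)CC/C(C)=C/[C@H]2OC(=O)C(COC(C)=O)=C12 | intermediate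
21 | (4E,6R,8S,10R)-10,13-diacetoxy-8-methacryloyloxy-1-oxogermacra-4,7(11)-dien-12,6-olide | C=C(C)C(=O)O[C@H]1C[C@@](C)(OC(C)=O)C(=O)CC/C(C)=C/[C@H]2OC(=O)C(COC(C)=O)=C12 | intermediate
22 | glaucolide A (4R,5R,6S,8S,10R) | C=C(C)C(=O)O[C@H]1C[C@@](C)(OC(C)=O)C(=O)CC[C@@]2(C)O[C@@H]2[C@H]2OC(=O)C(COC(C)=O)=C12 | target

## Step count

Total: 15 steps. Longest linear sequence: 13 steps (steps 1–3 and 6–15).

## Steps most likely to fail

**Step 12 (ring closure).** The risks are:
- medium-ring strain;
- exocyclic versus endocyclic regiochemistry;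
- five-membered closure of C7 onto the C1 ketone;
- the diastereomer ratio at C6.

The fallback sets out from 16 and comes back at 20, closing the rings one after the other with an aldehyde-selective organochromium reagent. AcOH/THF/H2O (3:1:1, rt) frees only the primary silyl ether and gives the propargylic alcohol F1. CBr4/PPh3 then gives the propargylic bromide F2. CrCl2 (6 equiv, THF/DMF, 2 mM, slow addition) forms a propargylchromium species that adds to the enal through its γ-carbon C7 and gives the ten-membered α-allenol F3. Pd(OAc)2 (10 mol %), 1,4-benzoquinone, LiOAc and AcOH under CO (1 atm) carry out an oxidative alkoxycarbonylation at the central allene carbon C11. Acetate opens the resulting π-allylpalladium at C13 and gives the 13-acetoxy butenolide silyl ether F4. HF·pyridine then gives 20, which is methacryloylated as in step 14.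

**Step 6 (aldol).** A ketone-derived enyne enol silane is a weaker and less tested nucleophile than ketene thioacetals, so conversion, site selectivity and ee are all uncertain. The fallback sets out from 6 and comes back at 11, making the C7–C8 bond after the aldol instead of before it. S-ethyl thioacetate with LDA/TMSCl gives the ketene silyl thioacetal F5. F5 and 6 react under the same Cu(OTf)2/(R,R)-t-Bu-box catalyst to give the silylated thioester aldol F6, and dilute HCl gives the thioester ketol F7. Coupling of F7 with alkyne 7 (PdCl2(dppf), P(2-furyl)3, CuI, Et3N, DMF, 50 °C) replaces the ethylthio group by the alkynyl group and gives 11.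

**Step 15 (epoxidation).** The ring may expose the face opposite to the one predicted. The fallback sets out from 21 and comes back at 22, and it delivers oxygen to the face that the electrophile does not attack. NBS in acetone/H2O at 0 °C forms the bromonium ion on the exposed face. Water opens it anti at the tertiary C4 and gives the bromohydrin F8. Ag2O in CH2Cl2 then closes the C4 oxygen onto C5 with inversion and gives 22.

## Further compounds

F1 | step 12 | (2E,7R,9S)-7-acetoxy-9-(tert-butyldimethylsilyloxy)-12-hydroxy-3,7-dimethyl-6-oxododec-2-en-10-ynal | O=C/C=C(C)/CCC(=O)[C@](C)(OC(C)=O)C[C@H](O[Si](C)(C)C(C)(C)C)C#CCO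
F2 | step 12 | (2E,7R,9S)-7-acetoxy-12-bromo-9-(tert-butyldimethylsilyloxy)-3,7-dimethyl-6-oxododec-2-en-10-ynal | O=C/C=C(C)/CCC(=O)[C@](C)(OC(C)=O)C[C@H](O[Si](C)(C)C(C)(C)C)C#CCBr
F3 | step 12 | (4E,6R,8S,10R)-10-acetoxy-8-(tert-butyldimethylsilyloxy)-6-hydroxy-7-vinylidene-4,10-dimethylcyclodec-4-en-1-one (germacrane locants) | C=C=C1[C@H](O)/C=C(C)/CCC(=O)[C@](C)(OC(C)=O)C[C@@H]1O[Si](C)(C)C(C)(C)C
F4 | step 12 | (4E,6R,8S,10R)-10,13-diacetoxy-8-(tert-butyldimethylsilyloxy)-1-oxogermacra-4,7(11)-dien-12,6-olide | CC(C)(C)[Si](C)(C)O[C@H]1C[C@@](C)(OC(C)=O)C(=O)CC/C(C)=C/[C@H]2OC(=O)C(COC(C)=O)=C12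
F5 | step 6 | 1-(ethylsulfanyl)-1-(trimethylsilyloxy)ethene | C=C(SCC)O[Si](C)(C)C
F6 | step 6 | S-ethyl (3R,8E)-10-acetoxy-3,8-dimethyl-4-oxo-3-(trimethylsilyloxy)dec-8-enethioate | CC(=O)OC/C=C(C)/CCC(=O)[C@](C)(O[Si](C)(C)C)CC(=O)SCC
F7 | step 6 | S-ethyl (3R,8E)-10-acetoxy-3-hydroxy-3,8-dimethyl-4-oxodec-8-enethioate | CC(=O)OC/C=C(C)/CCC(=O)[C@](C)(O)CC(=O)SCC
F8 | step 15 | (4R,5S,6S,8S,10R)-10,13-diacetoxy-5-bromo-4-hydroxy-8-methacryloyloxy-1-oxogermacr-7(11)-en-12,6-olide | C=C(C)C(=O)O[C@H]1C[C@@](C)(OC(C)=O)C(=O)CC[C@@](C)(O)[C@@H](Br)[C@H]2OC(=O)C(COC(C)=O)=C12
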